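**Retrosynthetic overview**
1. Target ⇒ its tri-tert-butyl ester (global acidolysis last); the malate C1 ester C–O bond ⇒ primary alkyl iodide + caesium salt of 4-tert-butyl (R)-malate (from (R)-malic acid via its acetonide).
2. Iodide ⇒ ω-hydroxy lactone ⇒ (hydrogenation with debenzylation) Z-alkene ⇒ Wittig reaction of a C8 benzyloxy ylide with a C4 aldehyde side chain.
3. Key C–C bond (quaternary C to CH, both core stereocentres) ⇒ catalytic asymmetric Mukaiyama–Michael addition of a 5-silyloxyfuran-2-carboxylate to tert-butyl (E)-4-oxobut-2-enoate.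
4. Ring order: the only ring, the γ-lactone, is bought as 5-oxotetrahydrofuran-2-carboxylic acid, dehydrogenated and aromatised to the silyloxyfuran, returns as a butenolide in the key step and is saturated by hydrogenation.

Assumption: the target is taken exactly as drawn, i.e. (S) at the chain CH, (S) at the quaternary lactone carbon and (R) in the malate unit.

**Route**

Step 1
Reactants: 1 5-oxotetrahydrofuran-2-carboxylic acid (racemic)
Product: 2 tert-butyl 5-oxotetrahydrofuran-2-carboxylate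
Conditions: t-BuOC(=NH)CCl3 (2 equiv), CH2Cl2/cyclohexane, rt
Reagents that add atoms: tert-butyl 2,2,2-trichloroacetimidate, CC(C)(C)OC(=N)C(Cl)(Cl)Cl
Why: Acid-promoted tert-butyl esterification with a trichloroacetimidate (the substrate acid protonates the imidate) is mild enough to leave the γ-lactone untouched.

Step 2
Reactants: 2 tert-butyl 5-oxotetrahydrofuran-2-carboxylate
Product: 4 tert-butyl 5-oxo-4-(phenylselanyl)tetrahydrofuran-2-carboxylate, via lithium lactone enolate 3 (not isolated)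
Conditions: LiN(SiMe3)2 (1.05 equiv), THF, −78 °C; then PhSeBr, −78 °C
Reagents that add atoms: phenylselenyl bromide, Br[Se]c1ccccc1
Why: Kinetic deprotonation at the unhindered lactone α-CH2 (rather than the hindered α-acyloxy tert-butyl ester CH) followed by enolate selenenylation gives the α-selenide as a diastereomer mixture, which does not matter.

Step 3
Reactants: 4 tert-butyl 5-oxo-4-(phenylselanyl)tetrahydrofuran-2-carboxylate
Product: 6 tert-butyl 5-oxo-2,5-dihydrofuran-2-carboxylate, via selenoxide 5 (not isolated)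
Conditions: 30% aq H2O2 (2.5 equiv), pyridine, CH2Cl2, 0 °C to rt
Reagents that add atoms: none
Why: Oxidation to the selenoxide and spontaneous syn-elimination toward the only β-hydrogens (C3) gives the butenolide (selenoxide elimination).

Step 4
Reactants: 6 tert-butyl 5-oxo-2,5-dihydrofuran-2-carboxylate
Product: 7 tert-butyl 5-[(triisopropylsilyl)oxy]furan-2-carboxylate
Conditions: i-Pr3SiOSO2CF3 (1.1 equiv), Et3N (1.3 equiv), CH2Cl2, 0 °C
Reagents that add atoms: triisopropylsilyl trifluoromethanesulfonate, CC(C)[Si](OS(=O)(=O)C(F)(F)F)(C(C)C)C(C)C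
Why: Soft enolisation and O-silylation of the doubly activated C2–H gives the aromatic 2-silyloxyfuran, and any β,γ-unsaturated isomer of 6 converges on the same furan.

Step 5
Reactants: 8 2,2-dimethoxyacetaldehyde (60% in water); 9 tert-butyl 2-(diethoxyphosphoryl)acetate
Product: 10 tert-butyl (E)-4,4-dimethoxybut-2-enoate
Conditions: K2CO3 (2 equiv), H2O/THF, 0 °C to rt
Reagents that add atoms: none
Why: Horner–Wadsworth–Emmons olefination with a stabilised phosphonate gives the E-enoate and tolerates the aqueous aldehyde.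

Step 6
Reactants: 10 tert-butyl (E)-4,4-dimethoxybut-2-enoate
Product: 11 tert-butyl (E)-4-oxobut-2-enoate
Conditions: 1 M aq HCl, THF, rt
Reagents that add atoms: water, O
Why: Acid-catalysed acetal hydrolysis under dilute acid at room temperature frees the aldehyde without cleaving the tert-butyl ester or isomerising the E-alkene.

Step 7
Reactants: 7 tert-butyl 5-[(triisopropylsilyl)oxy]furan-2-carboxylate; 11 tert-butyl (E)-4-oxobut-2-enoate
Product: 12 tert-butyl (2S)-2-[(2S)-1-tert-butoxy-1,4-dioxobutan-2-yl]-5-oxo-2,5-dihydrofuran-2-carboxylate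
Conditions: (2R,5R)-5-benzyl-2-tert-butyl-3-methylimidazolidin-4-one (20 mol %), CF3CO2H (20 mol %), H2O (2 equiv), 11 (1.5 equiv), CHCl3, −20 °C
Reagents that add atoms: none
Why: In this iminium-catalysed asymmetric Mukaiyama–Michael reaction the benzyl group of the (2R,5R)-amine blocks one face of the E-iminium ion of 11, so C5 of furan 7 adds to the exposed Re face of the β-carbon and sets the (S)-CH centre, the preferred approach of the furan sets the (S)-quaternary centre in the same bond formation (about 10:1 expected, minor epimer removed by chromatography), and water hydrolyses the silyl group and the product iminium ion.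

Step 8
Reactants: 13 8-bromooctan-1-ol
Product: 14 {[(8-bromooctyl)oxy]methyl}benzene
Conditions: BnOC(=NH)CCl3 (1.3 equiv), CF3SO3H (5 mol %), CH2Cl2/cyclohexane, 0 °C to rt
Reagents that add atoms: benzyl 2,2,2-trichloroacetimidate, N=C(OCc1ccccc1)C(Cl)(Cl)Cl
Why: Acid-catalysed O-benzylation with the trichloroacetimidate avoids the alkoxide that would attack the alkyl bromide in a Williamson ether synthesis.

Step 9
Reactants: 14 {[(8-bromooctyl)oxy]methyl}benzene
Product: 15 [8-(benzyloxy)octyl]triphenylphosphonium bromide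
Conditions: PPh3 (1.1 equiv), MeCN, reflux
Reagents that add atoms: triphenylphosphine, c1ccc(cc1)P(c1ccccc1)c1ccccc1
Why: SN2 quaternisation of triphenylphosphine by a primary bromide gives the Wittig salt.

Step 10
Reactants: 15 [8-(benzyloxy)octyl]triphenylphosphonium bromide; 12 tert-butyl (2S)-2-[(2S)-1-tert-butoxy-1,4-dioxobutan-2-yl]-5-oxo-2,5-dihydrofuran-2-carboxylate
Product: 17 tert-butyl (2S)-2-[(2S,4Z)-12-(benzyloxy)-1-tert-butoxy-1-oxododec-4-en-2-yl]-5-oxo-2,5-dihydrofuran-2-carboxylate, via ylide 16 (not isolated)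
Conditions: 15 (1.3 equiv), NaN(SiMe3)2 (1.25 equiv), THF, 0 °C; then 12, −78 °C to 0 °C
Reagents that add atoms: none
Why: In this Wittig olefination the non-stabilised ylide adds to the aldehyde at −78 °C faster than it deprotonates it, giving mainly the Z-alkene (geometry is irrelevant, it is hydrogenated next) without touching either stereocentre.

Step 11
Reactants: 17 tert-butyl (2S)-2-[(2S,4Z)-12-(benzyloxy)-1-tert-butoxy-1-oxododec-4-en-2-yl]-5-oxo-2,5-dihydrofuran-2-carboxylate
Product: 18 tert-butyl (2S)-2-[(2S)-1-tert-butoxy-12-hydroxy-1-oxododecan-2-yl]-5-oxotetrahydrofuran-2-carboxylate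
Conditions: H2 (3 atm), Pd(OH)2/C, EtOH/EtOAc, rt
Reagents that add atoms: none
Why: Catalytic hydrogenation saturates the chain alkene and the butenolide and hydrogenolyses the benzyl ether in one operation, while tert-butyl esters, lactone and both stereocentres are inert.

Step 12
Reactants: 18 tert-butyl (2S)-2-[(2S)-1-tert-butoxy-12-hydroxy-1-oxododecan-2-yl]-5-oxotetrahydrofuran-2-carboxylate
Product: 19 tert-butyl (2S)-2-[(2S)-1-tert-butoxy-12-iodo-1-oxododecan-2-yl]-5-oxotetrahydrofuran-2-carboxylate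
Conditions: [I][I] (1.3 equiv), PPh3 (1.3 equiv), imidazole (2 equiv), CH2Cl2, 0 °C to rt
Reagents that add atoms: iodine, [I][I]
Why: Appel-type iodination converts the primary alcohol into the iodide under neutral conditions that the lactone and tert-butyl esters tolerate.

Step 13
Reactants: 20 (R)-malic acid
Product: 21 [(4R)-2,2-dimethyl-5-oxo-1,3-dioxolan-4-yl]acetic acid
Conditions: Me2C(OMe)2, p-TsOH·H2O (cat.), rt
Reagents that add atoms: 2,2-dimethoxypropane, COC(C)(C)OC
Why: Transacetalisation ties the α-hydroxy acid into the five-membered dioxolanone, leaving only the C4 carboxyl free, and the stereocentre is not involved.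

Step 14
Reactants: 21 [(4R)-2,2-dimethyl-5-oxo-1,3-dioxolan-4-yl]acetic acid
Product: 22 tert-butyl [(4R)-2,2-dimethyl-5-oxo-1,3-dioxolan-4-yl]acetate
Conditions: t-BuOC(=NH)CCl3 (2 equiv), CH2Cl2/cyclohexane, rt
Reagents that add atoms: tert-butyl 2,2,2-trichloroacetimidate, CC(C)(C)OC(=N)C(Cl)(Cl)Cl
Why: Trichloroacetimidate tert-butyl esterification under anhydrous, weakly acidic conditions caps the free C4 acid and keeps the dioxolanone intact.

Step 15
Reactants: 22 tert-butyl [(4R)-2,2-dimethyl-5-oxo-1,3-dioxolan-4-yl]acetate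
Product: 23 (2R)-4-tert-butoxy-2-hydroxy-4-oxobutanoic acid
Conditions: AcOH/H2O/THF (2:1:1), 45 °C
Reagents that add atoms: none
Why: Mild acid hydrolysis of the acetonide (acetal hydrolysis) releases the α-hydroxy acid, and aqueous acetic acid is too weak to cleave the tert-butyl ester or racemise the centre.

Step 16
Reactants: 19 tert-butyl (2S)-2-[(2S)-1-tert-butoxy-12-iodo-1-oxododecan-2-yl]-5-oxotetrahydrofuran-2-carboxylate; 23 (2R)-4-tert-butoxy-2-hydroxy-4-oxobutanoic acid
Product: 25 4-tert-butyl 1-{(11S)-12-tert-butoxy-11-[(2S)-2-(tert-butoxycarbonyl)-5-oxotetrahydrofuran-2-yl]-12-oxododecyl} (2R)-2-hydroxybutanedioate, via caesium carboxylate 24 (not isolated)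
Conditions: 23 (1.5 equiv), Cs2CO3 (0.75 equiv), DMF, rt; then 19, rt
Reagents that add atoms: none
Why: SN2 O-alkylation of the caesium carboxylate by the primary iodide forms the malate C1 ester with unambiguous regiochemistry, the unprotected secondary hydroxyl being far less nucleophilic than the carboxylate.

Step 17
Reactants: 25 4-tert-butyl 1-{(11S)-12-tert-butoxy-11-[(2S)-2-(tert-butoxycarbonyl)-5-oxotetrahydrofuran-2-yl]-12-oxododecyl} (2R)-2-hydroxybutanedioate
Product: 26 (2S)-2-[(1S)-1-carboxy-11-{[(2R)-3-carboxy-2-hydroxypropanoyl]oxy}undecyl]-5-oxotetrahydrofuran-2-carboxylic acid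
Conditions: CF3CO2H/CH2Cl2 (1:1), rt; evaporate; MeCN/H2O, lyophilise
Reagents that add atoms: none
Why: Acidolysis of the three tert-butyl esters (loss of isobutene) frees all three acids, while the γ-lactone, the primary malate ester and the stereocentres are stable to anhydrous acid.

**Compound list**
1 | 5-oxotetrahydrofuran-2-carboxylic acid (racemic) | O=C(O)C1CCC(=O)O1 | starting material
2 | tert-butyl 5-oxotetrahydrofuran-2-carboxylate (racemic) | CC(C)(C)OC(=O)C1CCC(=O)O1 | intermediate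
3 | lithium 5-(tert-butoxycarbonyl)-4,5-dihydrofuran-2-olate (lactone enolate of 2) | [Li+].[O-]C1=CCC(C(=O)OC(C)(C)C)O1 | intermediate
4 | tert-butyl 5-oxo-4-(phenylselanyl)tetrahydrofuran-2-carboxylate (diastereomer mixture) | CC(C)(C)OC(=O)C1CC([Se]c2ccccc2)C(=O)O1 | intermediate
5 | tert-butyl 5-oxo-4-(phenylseleninyl)tetrahydrofuran-2-carboxylate (selenoxide) | CC(C)(C)OC(=O)C1CC([Se](=O)c2ccccc2)C(=O)O1 | intermediate
6 | tert-butyl 5-oxo-2,5-dihydrofuran-2-carboxylate (racemic) | CC(C)(C)OC(=O)C1C=CC(=O)O1 | intermediate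
7 | tert-butyl 5-[(triisopropylsilyl)oxy]furan-2-carboxylate | CC(C)[Si](Oc1ccc(o1)C(=O)OC(C)(C)C)(C(C)C)C(C)C | intermediate
8 | 2,2-dimethoxyacetaldehyde | COC(OC)C=O | starting material
9 | tert-butyl 2-(diethoxyphosphoryl)acetate | CCOP(=O)(OCC)CC(=O)OC(C)(C)C | starting material
10 | tert-butyl (E)-4,4-dimethoxybut-2-enoate | COC(OC)/C=C/C(=O)OC(C)(C)C | intermediate
11 | tert-butyl (E)-4-oxobut-2-enoate | O=C/C=C/C(=O)OC(C)(C)C | intermediate
12 | tert-butyl (2S)-2-[(2S)-1-tert-butoxy-1,4-dioxobutan-2-yl]-5-oxo-2,5-dihydrofuran-2-carboxylate | O=CC[C@H](C(=O)OC(C)(C)C)[C@]1(C(=O)OC(C)(C)C)C=CC(=O)O1 | intermediate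
13 | 8-bromooctan-1-ol | OCCCCCCCCBr | starting material
14 | {[(8-bromooctyl)oxy]methyl}benzene (benzyl 8-bromooctyl ether) | BrCCCCCCCCOCc1ccccc1 | intermediate
15 | [8-(benzyloxy)octyl]triphenylphosphonium bromide | [Br-].c1ccc(cc1)COCCCCCCCC[P+](c1ccccc1)(c1ccccc1)c1ccccc1 | intermediate
16 | [8-(benzyloxy)octylidene]triphenylphosphorane (ylide) | c1ccc(cc1)COCCCCCCCC=P(c1ccccc1)(c1ccccc1)c1ccccc1 | intermediate
17 | tert-butyl (2S)-2-[(2S,4Z)-12-(benzyloxy)-1-tert-butoxy-1-oxododec-4-en-2-yl]-5-oxo-2,5-dihydrofuran-2-carboxylate | c1ccc(cc1)COCCCCCCC/C=C\C[C@H](C(=O)OC(C)(C)C)[C@]1(C(=O)OC(C)(C)C)C=CC(=O)O1 | intermediate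
18 | tert-butyl (2S)-2-[(2S)-1-tert-butoxy-12-hydroxy-1-oxododecan-2-yl]-5-oxotetrahydrofuran-2-carboxylate | OCCCCCCCCCC[C@H](C(=O)OC(C)(C)C)[C@]1(C(=O)OC(C)(C)C)CCC(=O)O1 | intermediate
19 | tert-butyl (2S)-2-[(2S)-1-tert-butoxy-12-iodo-1-oxododecan-2-yl]-5-oxotetrahydrofuran-2-carboxylate | ICCCCCCCCCC[C@H](C(=O)OC(C)(C)C)[C@]1(C(=O)OC(C)(C)C)CCC(=O)O1 | intermediate
20 | (R)-malic acid, (2R)-2-hydroxybutanedioic acid | O=C(O)C[C@@H](O)C(=O)O | starting material
21 | [(4R)-2,2-dimethyl-5-oxo-1,3-dioxolan-4-yl]acetic acid | O=C(O)C[C@H]1OC(C)(C)OC1=O | intermediate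
22 | tert-butyl [(4R)-2,2-dimethyl-5-oxo-1,3-dioxolan-4-yl]acetate | CC(C)(C)OC(=O)C[C@H]1OC(C)(C)OC1=O | intermediate
23 | (2R)-4-tert-butoxy-2-hydroxy-4-oxobutanoic acid | CC(C)(C)OC(=O)C[C@@H](O)C(=O)O | intermediate
24 | caesium (2R)-4-tert-butoxy-2-hydroxy-4-oxobutanoate | CC(C)(C)OC(=O)C[C@@H](O)C(=O)[O-].[Cs+] | intermediate
25 | 4-tert-butyl 1-{(11S)-12-tert-butoxy-11-[(2S)-2-(tert-butoxycarbonyl)-5-oxotetrahydrofuran-2-yl]-12-oxododecyl} (2R)-2-hydroxybutanedioate | CC(C)(C)OC(=O)C[C@@H](O)C(=O)OCCCCCCCCCC[C@H](C(=O)OC(C)(C)C)[C@]1(C(=O)OC(C)(C)C)CCC(=O)O1 | intermediate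
26 | (2S)-2-[(1S)-1-carboxy-11-{[(2R)-3-carboxy-2-hydroxypropanoyl]oxy}undecyl]-5-oxotetrahydrofuran-2-carboxylic acid | O=C(O)C[C@@H](O)C(=O)OCCCCCCCCCC[C@H](C(=O)O)[C@]1(C(=O)O)CCC(=O)O1 | target

**Totals and risks**
Total steps: 17. Longest linear sequence: 10 (steps 1, 2, 3, 4, 7, 10, 11, 12, 16, 17).

The three steps most likely to fail:

Step 7. The bond is formed between two carbons that each carry a tert-butyl ester, and the diastereomer ratio of this reaction depends on the acid co-catalyst, the solvent and the ester size, so rate or the like/unlike ratio may suffer. An enantiomeric excess near 90% would also leave about 5% of a diastereomer once the (R)-malate is attached, so 17 should be enriched by chiral chromatography if needed. The fallback changes the ester pattern so that a small primary ester sits on the nucleophilic carbon; it sets out from 6 and comes back at 18. CF3CO2H/CH2Cl2 removes the tert-butyl group of 6 to give 5-oxo-2,5-dihydrofuran-2-carboxylic acid F1. Benzyl 2,2,2-trichloroacetimidate with catalytic CF3SO3H gives benzyl 5-oxo-2,5-dihydrofuran-2-carboxylate F2. i-Pr3SiOSO2CF3/Et3N gives benzyl 5-[(triisopropylsilyl)oxy]furan-2-carboxylate F3. The same iminium-catalysed Mukaiyama–Michael addition to 11 gives benzyl (2S)-2-[(2S)-1-tert-butoxy-1,4-dioxobutan-2-yl]-5-oxo-2,5-dihydrofuran-2-carboxylate F4. Wittig reaction with ylide 16 gives benzyl (2S)-2-[(2S,4Z)-12-(benzyloxy)-1-tert-butoxy-1-oxododec-4-en-2-yl]-5-oxo-2,5-dihydrofuran-2-carboxylate F5. H2 over Pd(OH)2/C saturates both alkenes and removes both benzyl groups to give (2S)-2-[(2S)-1-tert-butoxy-12-hydroxy-1-oxododecan-2-yl]-5-oxotetrahydrofuran-2-carboxylic acid F6. N,N-dimethylformamide di-tert-butyl acetal in toluene at 80 °C then esterifies only the carboxylic acid and gives 18.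

Step 10. The ylide is a strong base and aldehyde 12 is enolisable; enolisation can trigger retro-Michael loss of the furanolate or aldol side reactions. The fallback avoids any basic carbon nucleophile; it sets out from 12 and comes back at 18. Zn/CH2Br2/TiCl4 in THF/CH2Cl2 at 0 °C (non-basic methylenation) converts 12 into tert-butyl (2S)-2-[(2S)-1-tert-butoxy-1-oxopent-4-en-2-yl]-5-oxo-2,5-dihydrofuran-2-carboxylate F7. Cross-metathesis of F7 with an excess of {[(non-8-en-1-yl)oxy]methyl}benzene F8 (from purchased non-8-en-1-ol, NaH, BnBr) with the second-generation Grubbs catalyst RuCl2(=CHPh)(PCy3)(H2IMes) in CH2Cl2 at 40 °C gives tert-butyl (2S)-2-[(2S,4E)-12-(benzyloxy)-1-tert-butoxy-1-oxododec-4-en-2-yl]-5-oxo-2,5-dihydrofuran-2-carboxylate F9, together with some of its Z isomer 17; the electron-poor butenolide alkene does not take part. Hydrogenation of the mixture under the conditions of step 11 gives 18.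

Step 2. Deprotonation may compete at C2 (the α-acyloxy ester CH), and bis-selenenylation or Claisen self-condensation can lower the yield. The fallback replaces enolate chemistry by radical halogenation and elimination; it sets out from 2 and comes back at 7. N-Bromosuccinimide with 2,2'-azobis(2-methylpropionitrile) in PhCF3 at 80 °C brominates the captodative C2–H (flanked by the ring oxygen and the ester) to give tert-butyl 2-bromo-5-oxotetrahydrofuran-2-carboxylate F10. Et3N in CH2Cl2 at 0 °C eliminates HBr to tert-butyl 5-oxo-4,5-dihydrofuran-2-carboxylate F11, the β,γ-unsaturated isomer of 6. F11 is silylated under the conditions of step 4 and gives 7.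

**Further compounds**
F1 | step 7 | 5-oxo-2,5-dihydrofuran-2-carboxylic acid | O=C(O)C1C=CC(=O)O1
F2 | step 7 | benzyl 5-oxo-2,5-dihydrofuran-2-carboxylate | O=C(OCc1ccccc1)C1C=CC(=O)O1
F3 | step 7 | benzyl 5-[(triisopropylsilyl)oxy]furan-2-carboxylate | CC(C)[Si](Oc1ccc(o1)C(=O)OCc1ccccc1)(C(C)C)C(C)C
F4 | step 7 | benzyl (2S)-2-[(2S)-1-tert-butoxy-1,4-dioxobutan-2-yl]-5-oxo-2,5-dihydrofuran-2-carboxylate | O=CC[C@H](C(=O)OC(C)(C)C)[C@]1(C(=O)OCc2ccccc2)C=CC(=O)O1
F5 | step 7 | benzyl (2S)-2-[(2S,4Z)-12-(benzyloxy)-1-tert-butoxy-1-oxododec-4-en-2-yl]-5-oxo-2,5-dihydrofuran-2-carboxylate | c1ccc(cc1)COCCCCCCC/C=C\C[C@H](C(=O)OC(C)(C)C)[C@]1(C(=O)OCc2ccccc2)C=CC(=O)O1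
F6 | step 7 | (2S)-2-[(2S)-1-tert-butoxy-12-hydroxy-1-oxododecan-2-yl]-5-oxotetrahydrofuran-2-carboxylic acid | OCCCCCCCCCC[C@H](C(=O)OC(C)(C)C)[C@]1(C(=O)O)CCC(=O)O1
F7 | step 10 | tert-butyl (2S)-2-[(2S)-1-tert-butoxy-1-oxopent-4-en-2-yl]-5-oxo-2,5-dihydrofuran-2-carboxylate | C=CC[C@H](C(=O)OC(C)(C)C)[C@]1(C(=O)OC(C)(C)C)C=CC(=O)O1
F8 | step 10 | {[(non-8-en-1-yl)oxy]methyl}benzene | C=CCCCCCCCOCc1ccccc1
F9 | step 10 | tert-butyl (2S)-2-[(2S,4E)-12-(benzyloxy)-1-tert-butoxy-1-oxododec-4-en-2-yl]-5-oxo-2,5-dihydrofuran-2-carboxylate | c1ccc(cc1)COCCCCCCC/C=C/C[C@H](C(=O)OC(C)(C)C)[C@]1(C(=O)OC(C)(C)C)C=CC(=O)O1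
F10 | step 2 | tert-butyl 2-bromo-5-oxotetrahydrofuran-2-carboxylate | CC(C)(C)OC(=O)C1(Br)CCC(=O)O1
F11 | step 2 | tert-butyl 5-oxo-4,5-dihydrofuran-2-carboxylate | CC(C)(C)OC(=O)C1=CCC(=O)O1
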